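The numbers in the tables come from a simulation with made-up constants; the scatter is artificial.

A one-step world has no wait, but the runs you sent had one, an induction period: at 3.00 h the target read 0.1% in dawn and 0.3% in winter, and only later did it rise in a nearly straight line.

the same everywhere: starting material 10 mM
- dawn: partner 15 mM; second reagent 7.4 mM; third reagent 20 mM; run made earlier
- winter: partner 15 mM; second reagent 16 mM; third reagent 20 mM; run made earlier
- flask: partner 15.0 mM; second reagent 11.0 mM; third reagent 20.0 mM; time 30 h

| run | time / h | target / % | crystals / % |
|---|---|---|---|
| dawn | 1.00 | 0 | 0 |
| dawn | 3.00 | 0.1 | 0 |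
| dawn | 5.00 | 0.8 | 0.6 |
| dawn | 8.00 | 1.5 | 0 |
| dawn | 10.0 | 3.1 | 0 |
| dawn | 15.0 | 8.1 | 1.7 |
| dawn | 20.0 | 13.4 | 7.3 |
| winter | 1.33 | 0 | 0 |
| winter | 2.00 | 0 | 0.2 |
| winter | 3.00 | 0.3 | 1.2 |
| winter | 5.00 | 1.5 | 0 |
| winter | 8.00 | 3.6 | 0.8 |
| winter | 12.0 | 8.8 | 1.7 |
| winter | 20.0 | 22.1 | 15.5 |

(scatter of a reading: 0.5 percentage points)

- what is said of target includes crystals
- crystals is a solid; its amount is given per volume of the solution
- the earlier runs were read with a standard deviation of 0.5 percentage points

- the target and crystals together standing at 30 h, as a percentage of the starting material charged
- concentration of target in solution at 30 h, in percent of saturation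

For your quick number I counted in one unit, the climb time: the hours the straight rise needs for one whole charge. From the last two readings of each run, scatter included, it read 94.3 h in dawn and 60.2 h in winter. A power law in second reagent through those two values gave this flask a climb time of 74.9 h. Running each straight line back to zero and averaging put the wait at 7.03 h, so I committed to 30.7% of the charge as target and crystals together at 30 h.

Your forecast said 31%, with the solution at 105% of saturation. It took the same road, a lag “then a near-linear rise”, so our match is no check.

The flask gave 31.5% and 106% of saturation.

    second reagent + intermediate A → intermediate B (k = 0.150 /M/min)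
    crystals ⇌ target, rate k2*(cs2 - [target]) while solid is left; crystals form when [target] > cs2 (solubility = 0.590 mM, k = 0.0620 /min)
    starting material + second reagent → side product (k = 0.00140 /M/min)
    third reagent + intermediate B → target (k = 0.0600 /M/min)
    starting material + partner → intermediate A (k = 0.0880 /M/min)

The flask was not at rest at 30 h. By 300 h it stood 3.91 climb times past the wait, yet target and crystals together stood at 97.2% of the charge, so the straight line had bent. The neighbour flask charged with 4.0 mM of starting material stood at 38.7% of its own charge at 30 h; if I grant it the same wait, that is a climb time of 59.4 h, shorter than this flask's 74.9 h. Over the long stretch this flask's crystals went from 25.2% to 91.3%, its starting material from 21.1% to 0.00969%, and its second reagent from 50.1% to 10.1% of its own charge.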